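**Plan**
1. The target is an unsymmetrical dibenzyl ether of ring A (2,6-dibromo-3,4-dihydroxyphenyl) and ring B (2,3,6-tribromo-4,5-dihydroxyphenyl). It has no stereocentre, so no stereocontrol is needed.
2. Cuts, in order: (i) the four O–Si bonds of a tetra-TBS ether; (ii) the bond between C1 of ring A and its benzylic CH2, giving a ring-A aryl anion and the cation equivalent ClCH2–O–CH2–Ar(B); (iii) O–CH2Cl, the benzylic C–O and the three ring-B C–Br bonds, back to 4-methylcatechol; (iv) ring A back to 3,5-dibromosalicylaldehyde.
3. Enabling feature: C1 of ring A sits between the two bromine-bearing carbons C2 and C6. In the parent 3,5-dibromocatechol ether that C–H is the most acidic ring position, and its lithio form is the end point of any bromine migration. Ring B has no ring C–H and cannot be metalated.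
4. One event therefore fixes the site of C–C bond formation and keeps a 2,6-dibromo pattern that bromination of a 3,4-dihydroxybenzyl compound does not give. It also installs the whole CH2–O–CH2 bridge without any cross-etherification of two labile p-oxybenzyl alcohols.
5. Forward order: ring-A piece (2 steps), ring-B electrophile (5 steps), union of the halves, buffered fluoride deprotection. No ring is formed.

Key step: step 8

Remark: the SMILES contains no stereocentre and no isolable axis, so the compound is treated as achiral and "single enantiomer" needs no measure.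

**Step 1**
Reactants: 1 3,5-dibromo-2-hydroxybenzaldehyde (3,5-dibromosalicylaldehyde)
Product: 3 3,5-dibromobenzene-1,2-diol, via aryl formate 2 (not isolated)
Conditions: 30% aq H2O2 (1.3 equiv), NaOH (2.2 equiv), H2O/THF, N2, 0 °C → rt; then 1 M HCl
Reagents that add atoms: hydrogen peroxide, OO
Why: Dakin oxidation, in which hydroperoxide adds to the aldehyde, the ortho-phenoxide ring migrates from carbon to oxygen to give formate 2, and base cleaves 2 to the catechol, so the 3,5-dibromo pattern of the commercial aldehyde is carried over unchanged.

**Step 2**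
Reactants: 3 3,5-dibromobenzene-1,2-diol
Product: 4 3,5-dibromo-1,2-bis(tert-butyldimethylsilyloxy)benzene
Conditions: TBSCl (2.5 equiv), imidazole (5 equiv), DMF, rt
Reagents that add atoms: tert-butyldimethylsilyl chloride, CC(C)(C)[Si](C)(C)Cl
Why: Standard imidazole-promoted silylation of acidic phenols, giving bulky, non-chelating TBS ethers that survive amide bases, remove the ortho-directing power of oxygen and leave with fluoride at the end.

**Step 3**
Reactants: 5 4-methylbenzene-1,2-diol (4-methylcatechol)
Product: 6 3,4,6-tribromo-5-methylbenzene-1,2-diol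
Conditions: Br2 (3.3 equiv), AcOH, 0 °C → rt; aq NaHSO3 work-up
Reagents that add atoms: bromine, BrBr
Why: Exhaustive electrophilic aromatic bromination, in which each of the three free ring positions is ortho or para to a free OH (as in the preparation of tetrabromocatechol from catechol), so no regiochemical question arises and the bisulfite work-up returns any o-quinone to the catechol.

**Step 4**
Reactants: 6 3,4,6-tribromo-5-methylbenzene-1,2-diol
Product: 7 3,4,6-tribromo-5-methyl-1,2-bis(tert-butyldimethylsilyloxy)benzene
Conditions: TBSCl (2.6 equiv), imidazole (5 equiv), DMF, rt → 40 °C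
Reagents that add atoms: tert-butyldimethylsilyl chloride, CC(C)(C)[Si](C)(C)Cl
Why: Imidazole-promoted silylation of phenols, which works on 2,6-disubstituted acidic phenols such as 2,6-dibromophenol and uses the same group as ring A so that one final operation frees all four phenols.

**Step 5**
Reactants: 7 3,4,6-tribromo-5-methyl-1,2-bis(tert-butyldimethylsilyloxy)benzene
Product: 8 2,3,6-tribromo-4,5-bis(tert-butyldimethylsilyloxy)benzyl bromide
Conditions: NBS (1.1 equiv), AIBN (5 mol %), PhCF3, 85 °C
Reagents that add atoms: N-bromosuccinimide, O=C1CCC(=O)N1Br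
Why: Wohl–Ziegler bromination, in which the ring is fully substituted and only the benzylic C–H bonds can react, as in the conversion of 2,6-dibromotoluene into 2,6-dibromobenzyl bromide.

**Step 6**
Reactants: 8 2,3,6-tribromo-4,5-bis(tert-butyldimethylsilyloxy)benzyl bromide
Product: 9 2,3,6-tribromo-4,5-bis(tert-butyldimethylsilyloxy)benzyl alcohol
Conditions: Ag2CO3 (0.75 equiv), acetone/H2O 4:1, rt, dark
Reagents that add atoms: water, O
Why: Silver-assisted hydrolysis of a benzylic bromide, in which Ag+ abstracts bromide at room temperature, the para-silyloxy group supports the developing cation, water captures it, and the insoluble carbonate takes up the acid so the medium stays near neutral for the aryl silyl ethers.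

**Step 7**
Reactants: 9 2,3,6-tribromo-4,5-bis(tert-butyldimethylsilyloxy)benzyl alcohol
Product: 10 chloromethyl 2,3,6-tribromo-4,5-bis(tert-butyldimethylsilyloxy)benzyl ether
Conditions: (CH2O)n (1.5 equiv), TMSCl (4 equiv), CH2Cl2, 0 °C → rt; volatiles removed in vacuo, crude 10 used at once
Reagents that add atoms: paraformaldehyde (as formaldehyde), C=O; chlorotrimethylsilane, C[Si](C)(C)Cl
Why: Chloromethylation of an alcohol with paraformaldehyde and TMSCl, the usual preparation of alkoxymethyl chlorides of the BOMCl type, under which aryl TBS ethers of electron-poor phenols tolerate the anhydrous HCl that forms.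

**Step 8**
Reactants: 4 3,5-dibromo-1,2-bis(tert-butyldimethylsilyloxy)benzene; 10 chloromethyl 2,3,6-tribromo-4,5-bis(tert-butyldimethylsilyloxy)benzyl ether
Product: 12 2,6-dibromo-3,4-bis(tert-butyldimethylsilyloxy)benzyl 2,3,6-tribromo-4,5-bis(tert-butyldimethylsilyloxy)benzyl ether, via aryllithium 11 (not isolated)
Conditions: 4 (1.3 equiv), commercial LDA solution (1.25 equiv), THF, −78 °C, 45 min; then 10 (1.0 equiv) in THF, −78 → −50 °C; aq NH4Cl
Reagents that add atoms: lithium diisopropylamide, [Li]N(C(C)C)C(C)C (gives the lithium of 11; none of its atoms stays in 12)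
Why: LDA removes the only ring proton of 4 that lies between the two bromine-bearing carbons (C4–H), since two ortho bromines acidify it more than one bromine plus one silyloxy group acidify C6–H, and the bulky, non-chelating OTBS group next to C6–H both shields that proton and offers lithium no directing lone pair. The 2,6-dibromoaryllithium 11 so formed is already the most stabilised anion that a bromine migration (halogen dance) could reach, so the bromine pattern should stay fixed, and at −78 °C it should not lose LiBr to an aryne. 11 then displaces chloride from the oxocarbenium-like carbon of the α-chloro ether 10, which forms the aryl–CH2 bond and delivers at once the complete unsymmetrical ArCH2–O–CH2Ar′ skeleton with all five bromines in place. The closest known reaction types are the LDA lithiation of 1,3-dibromoarenes at C2 and the alkoxymethylation of aryllithium or aryl Grignard reagents with MOMCl or BOMCl. No ring is closed and no stereocentre is formed. The step needs C–Cl substitution to win over Br/Li exchange and proton transfer: ring B of 10 has no ring hydrogen, exchange at any of its three C–Br bonds would give an aryllithium with at most one ortho bromine and is therefore uphill from 11, and an α-chloro ether reacts with an aryllithium at −78 °C far faster than these side paths.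

**Step 9**
Reactants: 12 2,6-dibromo-3,4-bis(tert-butyldimethylsilyloxy)benzyl 2,3,6-tribromo-4,5-bis(tert-butyldimethylsilyloxy)benzyl ether
Product: 13 2,6-dibromo-3,4-dihydroxybenzyl 2,3,6-tribromo-4,5-dihydroxybenzyl ether (target)
Conditions: TBAF (4.4 equiv), AcOH (5 equiv), THF, argon, 0 °C; pH 5–6 aqueous work-up
Reagents that add atoms: none
Why: Fluoride-induced cleavage of aryl silyl ethers, in which acetic acid protonates each phenoxide as it forms, blocking para-quinone methide expulsion of the benzylic alkoxide and air oxidation of catecholates, while neither the C–Br bonds nor the dibenzyl ether react with fluoride.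

**Compound list**
1 | 3,5-dibromo-2-hydroxybenzaldehyde | O=Cc1cc(Br)cc(Br)c1O | starting material
2 | 3,5-dibromo-2-hydroxyphenyl formate (aryl formate, formed in the flask) | O=COc1cc(Br)cc(Br)c1O | intermediate
3 | 3,5-dibromobenzene-1,2-diol | Oc1cc(Br)cc(Br)c1O | intermediate
4 | 3,5-dibromo-1,2-bis(tert-butyldimethylsilyloxy)benzene | CC(C)(C)[Si](C)(C)Oc1cc(Br)cc(Br)c1O[Si](C)(C)C(C)(C)C | intermediate
5 | 4-methylbenzene-1,2-diol | Cc1ccc(O)c(O)c1 | starting material
6 | 3,4,6-tribromo-5-methylbenzene-1,2-diol | Cc1c(Br)c(O)c(O)c(Br)c1Br | intermediate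
7 | 3,4,6-tribromo-5-methyl-1,2-bis(tert-butyldimethylsilyloxy)benzene | Cc1c(Br)c(O[Si](C)(C)C(C)(C)C)c(O[Si](C)(C)C(C)(C)C)c(Br)c1Br | intermediate
8 | 2,3,6-tribromo-4,5-bis(tert-butyldimethylsilyloxy)benzyl bromide | BrCc1c(Br)c(O[Si](C)(C)C(C)(C)C)c(O[Si](C)(C)C(C)(C)C)c(Br)c1Br | intermediate
9 | 2,3,6-tribromo-4,5-bis(tert-butyldimethylsilyloxy)benzyl alcohol | OCc1c(Br)c(O[Si](C)(C)C(C)(C)C)c(O[Si](C)(C)C(C)(C)C)c(Br)c1Br | intermediate
10 | chloromethyl 2,3,6-tribromo-4,5-bis(tert-butyldimethylsilyloxy)benzyl ether | ClCOCc1c(Br)c(O[Si](C)(C)C(C)(C)C)c(O[Si](C)(C)C(C)(C)C)c(Br)c1Br | intermediate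
11 | 2,6-dibromo-3,4-bis(tert-butyldimethylsilyloxy)phenyllithium (aryllithium, formed in the flask) | [Li]c1c(Br)cc(O[Si](C)(C)C(C)(C)C)c(O[Si](C)(C)C(C)(C)C)c1Br | intermediate
12 | 2,6-dibromo-3,4-bis(tert-butyldimethylsilyloxy)benzyl 2,3,6-tribromo-4,5-bis(tert-butyldimethylsilyloxy)benzyl ether | CC(C)(C)[Si](C)(C)Oc1cc(Br)c(COCc2c(Br)c(O[Si](C)(C)C(C)(C)C)c(O[Si](C)(C)C(C)(C)C)c(Br)c2Br)c(Br)c1O[Si](C)(C)C(C)(C)C | intermediate
13 | 2,6-dibromo-3,4-dihydroxybenzyl 2,3,6-tribromo-4,5-dihydroxybenzyl ether | Oc1cc(Br)c(COCc2c(Br)c(O)c(O)c(Br)c2Br)c(Br)c1O | target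

Total step count: 9. Longest linear sequence: 7 (steps 3–9).

**Steps most likely to fail**

**Step 8.** Three processes could intervene. Bromine–lithium scrambling could occur between the aryllithium and the tribromoaryl electrophile. The aryllithium could lose LiBr to an aryne before substitution is complete. Diisopropylamine could consume the α-chloro ether.

The fallback joins the halves at C–O instead of C–C. It sets out from 4 and 8 and comes back at 12. 4 is lithiated as before, and 11 is quenched at −78 °C with the small, bromine-free electrophile DMF to give 2,6-dibromo-3,4-bis(tert-butyldimethylsilyloxy)benzaldehyde F1. DIBAL-H in CH2Cl2 at −78 °C reduces this to 2,6-dibromo-3,4-bis(tert-butyldimethylsilyloxy)benzyl alcohol F2. A neutral, Ag2O-promoted Williamson-type etherification of F2 with bromide 8 (CH2Cl2, 4 Å MS) should then give 12.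

**Step 6.** The para silyl group could be lost from the benzylic cation, which would collapse towards a para-quinone methide. The base-labile aryl silyl ethers could also hydrolyse in the aqueous medium.

The fallback avoids ionisation and water by passing through the aldehyde oxidation level. It sets out from 8 and comes back at 9. N-Methylmorpholine N-oxide in dry MeCN (4 Å MS, rt) attacks the benzylic carbon by SN2 and eliminates (Kornblum-type oxidation) to give 2,3,6-tribromo-4,5-bis(tert-butyldimethylsilyloxy)benzaldehyde F3. DIBAL-H in CH2Cl2 at −78 °C then reduces F3 to 9.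

**Step 7.** HCl could ionise the p-silyloxybenzyl alcohol and convert it to the benzylic chloride. The chloromethyl ether could also condense with unreacted alcohol to give the symmetrical formal.

The fallback builds the O–CH2 unit without acid and unmasks the chloride afterwards. It sets out from 9 and comes back at 10. DMSO/Ac2O/AcOH at rt (Pummerer-type methylthiomethylation) gives methylthiomethyl 2,3,6-tribromo-4,5-bis(tert-butyldimethylsilyloxy)benzyl ether F4. SO2Cl2 in CH2Cl2 at 0 °C then cleaves the C–S bond to give 10, and only volatiles need to be removed.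

**Further compounds**
F1 | step 8 | 2,6-dibromo-3,4-bis(tert-butyldimethylsilyloxy)benzaldehyde | O=Cc1c(Br)cc(O[Si](C)(C)C(C)(C)C)c(O[Si](C)(C)C(C)(C)C)c1Br
F2 | step 8 | 2,6-dibromo-3,4-bis(tert-butyldimethylsilyloxy)benzyl alcohol | OCc1c(Br)cc(O[Si](C)(C)C(C)(C)C)c(O[Si](C)(C)C(C)(C)C)c1Br
F3 | step 6 | 2,3,6-tribromo-4,5-bis(tert-butyldimethylsilyloxy)benzaldehyde | O=Cc1c(Br)c(O[Si](C)(C)C(C)(C)C)c(O[Si](C)(C)C(C)(C)C)c(Br)c1Br
F4 | step 7 | methylthiomethyl 2,3,6-tribromo-4,5-bis(tert-butyldimethylsilyloxy)benzyl ether | CSCOCc1c(Br)c(O[Si](C)(C)C(C)(C)C)c(O[Si](C)(C)C(C)(C)C)c(Br)c1Br
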